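## Retrosynthetic overview

1. Target ⇒ C14–C15 disconnection (hydroboration / B‑alkyl Suzuki): bicyclic oct‑7‑enyl lactone + (1E,3E)‑dienyl iodide from cinnamaldehyde.
2. Bicyclic core ⇒ Wittig / oxa‑Michael (THF ring, O–C3) / lactonisation (γ‑lactone; C3 fixed by cis‑fusion) from the lactol of an α‑hydroxy‑γ‑lactone.
3. α‑Hydroxy‑γ‑lactone ⇒ C4–C5 disconnection: lactate‑dioxolanone enolate + (S)‑2‑methyl‑2‑(oct‑7‑enyl)oxirane, with in‑situ translactonisation (this lactone ring later becomes the THF ring).
4. Epoxide ⇒ diol ⇒ dioxolanone; C7–C8 disconnection by mixed Kolbe electrolysis of a dioxolanone‑acetic acid with oct‑7‑enoic acid.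
5. Both quaternary centres (C4, C6) ⇐ one building block, the (R)‑lactic acid / pivalaldehyde dioxolanone. Ring order: oxirane → γ‑lactone (future THF) → THF + γ‑lactone bicycle.

Assumption: core atoms are labelled C1 (lactone C=O), C2, C3 (ring‑fusion CH–O), C4 (ring‑fusion C–Me), C5 (CH2), C6 (quaternary ether carbon), chain C7–C18; the target is (3S,4S,6S), i.e. (3aS,5S,6aS) in furo[3,2‑b]furanone numbering.

## Route

**Step 1**
Reactants: 1, (R)‑lactic acid (D‑lactic acid); 2, pivalaldehyde
Product: 3, (2R,5R)‑2‑tert‑butyl‑5‑methyl‑1,3‑dioxolan‑4‑one (cis)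
Conditions: TsOH·H2O (cat.), H2SO4 (cat.), pentane, reflux, Dean–Stark; recrystallise (pentane, −78 °C)
Reagents that add atoms: pivalaldehyde, CC(C)(C)C=O
Why: Acid‑catalysed acetalisation under thermodynamic control (Seebach self‑regeneration‑of‑stereocentres template); the lactate centre directs the new acetal centre cis, and crystallisation gives the pure cis isomer.

**Step 2**
Reactants: 3, (2R,5R)‑dioxolanone; 4, benzyl bromoacetate
Product: 5, benzyl 2‑[(2R,4S)‑2‑tert‑butyl‑4‑methyl‑5‑oxo‑1,3‑dioxolan‑4‑yl]acetate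
Conditions: LDA, THF, −78 °C; then 4, −78 → −30 °C
Reagents that add atoms: benzyl bromoacetate, BrCC(=O)OCc1ccccc1
Why: Seebach enolate alkylation: the planar enolate keeps only the acetal centre, whose t‑Bu group forces the electrophile to enter anti, so CH2CO2Bn replaces H with retention and sets the future C6 (S).

**Step 3**
Reactants: 5, benzyl ester
Product: 6, 2‑[(2R,4S)‑2‑tert‑butyl‑4‑methyl‑5‑oxo‑1,3‑dioxolan‑4‑yl]acetic acid (the pivalaldehyde acetal of (S)‑citramalic acid)
Conditions: H2 (1 atm), 10% Pd/C, EtOAc, rt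
Reagents that add atoms: none
Why: Pd‑catalysed hydrogenolysis of the benzyl ester; the acylal and the quaternary centre are inert.

**Step 4** (electrochemical key C–C bond, C7–C8)
Reactants: 6, dioxolanone‑acetic acid; 7, oct‑7‑enoic acid (6 equiv)
Product: 8, (2R,5S)‑2‑tert‑butyl‑5‑methyl‑5‑(oct‑7‑en‑1‑yl)‑1,3‑dioxolan‑4‑one
Conditions: Pt anode / Pt cathode, undivided cell, MeOH, Et3N (5% neutralisation), ca. 200 mA cm⁻², 20–30 °C, to pH ≈ 8
Reagents that add atoms: oct‑7‑enoic acid, C=CCCCCCC(=O)O
Why: Mixed Kolbe electrolysis: anodic decarboxylation gives the β‑oxygenated primary radical of 6 and the hept‑6‑enyl radical (too slow to cyclise), which cross‑couple at the electrode with excess 7; the stereocentre is β to the radical and untouched.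

**Step 5**
Reactants: 8, alkylated dioxolanone
Product: 9, (S)‑2‑methyldec‑9‑ene‑1,2‑diol
Conditions: LiAlH4, THF, 0 °C → rt
Reagents that add atoms: none
Why: Hydride reduction of the acylal lactone to the 1,2‑diol (the pivalaldehyde part leaves as neopentyl alcohol); no bond at the stereocentre is broken.

**Step 6**
Reactants: 9, diol
Product: 10, (S)‑2‑methyl‑2‑(oct‑7‑en‑1‑yl)oxirane
Conditions: TsCl, Et3N, DMAP (cat.), CH2Cl2, 0 °C; then K2CO3, MeOH, rt
Reagents that add atoms: none
Why: Selective primary tosylation then intramolecular Williamson closure by the tertiary alkoxide; the C–O bond at the stereocentre is never cleaved, so configuration is retained.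

**Step 7** (proposed new step; C4–C5 bond, C4 stereocentre, first ring of the core)
Reactants: 10, (S)‑epoxide; 3, (2R,5R)‑dioxolanone (1.5 equiv)
Product: 11, (3S,5S)‑3‑hydroxy‑3,5‑dimethyl‑5‑(oct‑7‑en‑1‑yl)dihydrofuran‑2(3H)‑one (pivalaldehyde is lost)
Conditions: 3, LiHMDS, THF, −78 °C; then 10, BF3·OEt2 (1.2 equiv), −78 → −40 °C; aq. NH4Cl; then TsOH (cat.), CH2Cl2, rt
Reagents that add atoms: dioxolanone 3 (supplies C3, C4, the C4 methyl and both oxygens), C[C@H]1O[C@@H](C(C)(C)C)OC1=O
Why: Proposed new method: BF3‑activated opening of a 2,2‑disubstituted epoxide at its CH2 terminus by the lithium enolate of the lactate dioxolanone, not yet shown for this enolate class to my knowledge; BF3 makes the epoxide reactive at −78 °C where the enolate is still stable, SN2 attack at the unhindered CH2 leaves C6 untouched and occurs on the enolate face anti to t‑Bu (sets C4 = S), and the freed tertiary alkoxide then attacks the acylal C=O (5‑exo‑trig) expelling pivalaldehyde to give the γ‑lactone; the closest known reactions are Yamaguchi/Ganem‑type BF3‑promoted epoxide openings by organolithiums and enolates, and Seebach alkylations of this enolate with alkyl halides.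

**Step 8**
Reactants: 11, α‑hydroxy‑γ‑lactone
Product: 12, (2RS,3S,5S)‑3,5‑dimethyl‑5‑(oct‑7‑en‑1‑yl)oxolane‑2,3‑diol (lactol, anomeric mixture)
Conditions: DIBAL‑H (2.2 equiv), CH2Cl2, −78 °C
Reagents that add atoms: none
Why: Partial reduction of the lactone to the lactol via the stable tetrahedral aluminate at −78 °C; the stereocentres are untouched and the anomeric mixture is inconsequential.

**Step 9**
Reactants: 12, lactol; 13, methyl (triphenylphosphoranylidene)acetate
Product: 14, (3aS,5S,6aS)‑5,6a‑dimethyl‑5‑(oct‑7‑en‑1‑yl)tetrahydrofuro[3,2‑b]furan‑2(3H)‑one (cis‑fused 2,6‑dioxabicyclo[3.3.0]octan‑3‑one)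
Conditions: 13 (1.5 equiv), toluene, 90 °C; then DBU, rt → 60 °C (one pot)
Reagents that add atoms: methyl (triphenylphosphoranylidene)acetate, COC(=O)C=P(c1ccccc1)(c1ccccc1)c1ccccc1
Why: Wittig olefination of the ring‑opened hydroxy‑aldehyde, then base‑mediated 5‑exo oxa‑Michael addition of the tertiary C6–OH and lactonisation of the C4–OH; only the cis‑fused isomer can lactonise and the other adduct reverts by retro‑Michael, so C3 (S) is set by C4.

**Step 10**
Reactants: 15, (E)‑cinnamaldehyde; 16, iodoform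
Product: 17, (1E,3E)‑(4‑iodobuta‑1,3‑dien‑1‑yl)benzene
Conditions: CrCl2, CHI3, THF, 0 °C
Reagents that add atoms: iodoform, IC(I)I
Why: Takai iodo‑olefination gives the E‑vinyl iodide selectively and leaves the existing E‑alkene untouched.

**Step 11**
Reactants: 14, bicyclic oct‑7‑enyl lactone; 17, dienyl iodide
Product: 18, plakortone P, (3aS,5S,6aS)‑5,6a‑dimethyl‑5‑[(9E,11E)‑12‑phenyldodeca‑9,11‑dien‑1‑yl]tetrahydrofuro[3,2‑b]furan‑2(3H)‑one
Conditions: 9‑BBN, THF, 0 °C → rt; then 17, Pd(dppf)Cl2 (5 mol%), AsPh3, K3PO4, DMF/H2O, rt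
Reagents that add atoms: dienyl iodide 17, I/C=C/C=C/c1ccccc1 (9‑BBN contributes only H)
Why: Anti‑Markovnikov hydroboration of the terminal alkene followed by B‑alkyl Suzuki–Miyaura coupling, which is stereoretentive at the dienyl iodide; the diene is introduced last and never sees the electrolysis, hydrides or Lewis acid.

## Compound list

1 | (R)‑lactic acid | C[C@@H](O)C(=O)O | starting material
2 | pivalaldehyde | CC(C)(C)C=O | starting material
3 | (2R,5R)‑2‑tert‑butyl‑5‑methyl‑1,3‑dioxolan‑4‑one | C[C@H]1O[C@@H](C(C)(C)C)OC1=O | intermediate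
4 | benzyl bromoacetate | BrCC(=O)OCc1ccccc1 | starting material
5 | benzyl 2‑[(2R,4S)‑2‑tert‑butyl‑4‑methyl‑5‑oxo‑1,3‑dioxolan‑4‑yl]acetate | C[C@@]1(CC(=O)OCc2ccccc2)O[C@@H](C(C)(C)C)OC1=O | intermediate
6 | 2‑[(2R,4S)‑2‑tert‑butyl‑4‑methyl‑5‑oxo‑1,3‑dioxolan‑4‑yl]acetic acid | C[C@@]1(CC(=O)O)O[C@@H](C(C)(C)C)OC1=O | intermediate
7 | oct‑7‑enoic acid | C=CCCCCCC(=O)O | starting material
8 | (2R,5S)‑2‑tert‑butyl‑5‑methyl‑5‑(oct‑7‑en‑1‑yl)‑1,3‑dioxolan‑4‑one | C[C@@]1(CCCCCCC=C)O[C@@H](C(C)(C)C)OC1=O | intermediate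
9 | (S)‑2‑methyldec‑9‑ene‑1,2‑diol | C[C@@](CO)(CCCCCCC=C)O | intermediate
10 | (S)‑2‑methyl‑2‑(oct‑7‑en‑1‑yl)oxirane | C[C@]1(CCCCCCC=C)CO1 | intermediate
11 | (3S,5S)‑3‑hydroxy‑3,5‑dimethyl‑5‑(oct‑7‑en‑1‑yl)dihydrofuran‑2(3H)‑one | C[C@]1(CCCCCCC=C)C[C@](C)(O)C(=O)O1 | intermediate
12 | (2RS,3S,5S)‑3,5‑dimethyl‑5‑(oct‑7‑en‑1‑yl)oxolane‑2,3‑diol | C[C@]1(CCCCCCC=C)C[C@](C)(O)C(O)O1 | intermediate
13 | methyl (triphenylphosphoranylidene)acetate | COC(=O)C=P(c1ccccc1)(c1ccccc1)c1ccccc1 | starting material
14 | (3aS,5S,6aS)‑5,6a‑dimethyl‑5‑(oct‑7‑en‑1‑yl)tetrahydrofuro[3,2‑b]furan‑2(3H)‑one | C[C@]1(CCCCCCC=C)C[C@]2(C)OC(=O)C[C@@H]2O1 | intermediate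
15 | (E)‑cinnamaldehyde | O=C/C=C/c1ccccc1 | starting material
16 | iodoform | IC(I)I | starting material
17 | (1E,3E)‑(4‑iodobuta‑1,3‑dien‑1‑yl)benzene | I/C=C/C=C/c1ccccc1 | intermediate
18 | plakortone P | C[C@]1(CCCCCCCC/C=C/C=C/c2ccccc2)C[C@]2(C)OC(=O)C[C@@H]2O1 | target

## Summary

Total steps: 11. Longest linear sequence: 10 (Steps 1–9 and 11).

Three steps most likely to fail:

1. **Step 7 (proposed new enolate/epoxide union).** Risks are enolate decomposition, BF3‑induced epoxide rearrangement, or attack at the tertiary carbon. Fallback with known chemistry: oxidise the primary alcohol of 9 to the aldehyde and silylate the tertiary OH; run the established aldol addition of the lithium enolate of 3 to that aldehyde (same anti‑to‑t‑Bu control of C4); remove the new C5 hydroxyl by Barton–McCombie deoxygenation; then acid‑mediated desilylation/translactonisation gives 11.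

2. **Step 4 (mixed Kolbe).** Risks are the statistical product mixture and partial methanolysis of the acylal. Fallback: replace the electrode radical–radical coupling by a catalytic cross‑coupling, namely Ni/Ir metallaphotoredox decarboxylative C(sp3)–C(sp3) coupling of 6 with 7‑bromohept‑1‑ene to give 8.

3. **Step 9 (Wittig / oxa‑Michael / lactonisation on a hindered lactol).** Risks are a sluggish Wittig next to the quaternary carbinol and slow addition of the tertiary alcohol. Fallback: reverse the ring order — Z‑selective Ando/Still–Gennari olefination of 12 gives the Z‑enoate, which lactonises to the 5,5‑disubstituted butenolide; a separate DBU‑ or TBAF‑mediated oxa‑Michael addition of the C6–OH then closes the THF ring, as in seco‑plakortolide → plakortone closures.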